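The cyclohexane ring is opened at C5–C6, and its two arms are then detached from the cyclopentane at C3a–C4 and C7a–C7. The feature used is the ring C1–C2–C3–C3a–C7a: its neighbouring stereocentres C3, C3a and C7a send their bonds to C1′, C4 and C7 to alternating faces. In one flask a 1-ethoxyvinyl cuprate attacks C3a of the precursor, an (S)-2-methylcyclopent-2-enone that carries only the E-dienyl chain at C4 (target C3), opposite that chain. The C7a enolate then adds to 2,2-dimethoxyacetaldehyde opposite the new group. This fixes both arms, the quaternary carbon and the trans ring fusion. The configuration left at C7 is not used; it is reset through a ketone.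

Key step: step 7

Remarks on the chemistry (assumptions and design corrections)
- **Numbering and faces.** The indane numbering of the target is used for every ring compound, and the side chain is C1′–C7′. "Bottom" is the face of the C7a methyl group. C4 (seen from the five-membered ring), the 4-OH and Br of the target are bottom. H3a, the C3 side chain, C7 (seen from the five-membered ring) and the 4-methyl group are top. The target is (3S,3aS,4R,7S,7aS), with Br equatorial and 4-OH axial.
- **C7 configuration (assumption).** A chair, metal-bridged aldol transition state with the acetal carbon equatorial puts O7 anti to C3a. After ring closure this hydroxyl is equatorial, which is already the configuration of the C–Br bond. A substitution with inversion therefore cannot start from it. The aldol product and its successors are drawn as this epimer. The other C7 epimer may be carried along, and both merge in the C7 ketone, which is then reduced to the axial alcohol.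
- **Precursor design.** The hydrogen at C3 of the enone precursor is doubly allylic and vinylogously acidic. Dehydrogenation of a 3-substituted cyclopentanone offers no reliable control over where the C=C bond forms. The enone is therefore made from an enantiopure cyclopentenediol monoacetate by allylic substitution and neutral oxidation. This fixes the alkene position and avoids base.
- **Role of the enol ether.** The 1-ethoxyvinyl group also protects the C4 ketone while the C1 ketone is removed. Compounds that contain it are worked up at pH ≥ 7 and chromatographed on Et3N-washed silica.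
- **Drying of the aldehyde.** 2,2-Dimethoxyacetaldehyde is sold as an aqueous solution. It is extracted into CH2Cl2, dried and distilled before use.

Step 1
Reactants: 1 6-methylhept-5-en-2-one
Product: 3 6-methylhept-5-en-1-yne, via enol phosphate 2 (not isolated)
Conditions: LDA (1.05 equiv), THF, −78 °C; ClP(O)(OEt)2, −78 °C → rt; LDA (2.3 equiv), −78 °C → rt; H2O
Reagents that add atoms: none
Why: Kinetic deprotonation at the methyl group, O-phosphorylation and LDA-induced elimination of diethyl phosphate (the enol phosphate route from methyl ketones to terminal alkynes) should convert the acetyl group into an ethynyl group and leave the trisubstituted alkene alone.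

Step 2
Reactants: 3 6-methylhept-5-en-1-yne
Product: 5 (1E)-1-iodo-2,6-dimethylhepta-1,5-diene, via alkenylalane 4 (not isolated)
Conditions: Me3Al (2 equiv), Cp2ZrCl2 (0.25 equiv), CH2Cl2, 0 °C → rt; I2, THF, −30 → 0 °C
Reagents that add atoms: trimethylaluminium C[Al](C)C; iodine II
Why: Zirconium-catalysed Negishi carboalumination adds methyl and aluminium syn across the alkyne with aluminium at the terminus, and iodinolysis with retention should give the E-trisubstituted alkenyl iodide that carries the C1′=C2′ geometry of the target.

Step 3
Reactants: 5 (1E)-1-iodo-2,6-dimethylhepta-1,5-diene; 6 (1R,4S)-cis-4-acetoxycyclopent-2-en-1-ol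
Product: 9 (1R,4R)-4-[(1E)-2,6-dimethylhepta-1,5-dienyl]cyclopent-2-en-1-ol (trans), via alkenyllithium 7 (not isolated), via lithium borate 8 (not isolated)
Conditions: 5, t-BuLi (2 equiv), Et2O, −78 °C; MeB(pin), −78 → 0 °C; then 6, NiCl2(PPh3)2 (10 mol %), t-BuCN, NaI, THF, rt
Reagents that add atoms: none
Why: In this nickel-catalysed allylic substitution with a lithium alkenylborate, Ni(0) ionises the acetate from the face opposite to it and the alkenyl group passes from boron to nickel and is delivered on the nickel face, so C3 forms with net inversion (trans to the hydroxyl), and coupling at the allyl terminus remote from the carbinol gives the 1,4-product.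

Step 4
Reactants: 9 (1R,4R)-4-[(1E)-2,6-dimethylhepta-1,5-dienyl]cyclopent-2-en-1-ol
Product: 10 (4R)-4-[(1E)-2,6-dimethylhepta-1,5-dienyl]cyclopent-2-en-1-one
Conditions: MnO2 (excess), CH2Cl2, rt
Reagents that add atoms: none
Why: Manganese dioxide oxidises the allylic alcohol under neutral heterogeneous conditions, so the alkene stays where the monoacetate placed it and the doubly allylic C3 hydrogen should not be exchanged.

Step 5
Reactants: 10 (4R)-4-[(1E)-2,6-dimethylhepta-1,5-dienyl]cyclopent-2-en-1-one
Product: 11 (4S)-4-[(1E)-2,6-dimethylhepta-1,5-dienyl]-2-iodocyclopent-2-en-1-one (same spatial arrangement at C3; the descriptor changes with the priorities)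
Conditions: I2, pyridine–CH2Cl2 (1:1), 0 °C → rt
Reagents that add atoms: iodine II
Why: α-Iodination of an enone by iodine–pyridine (conjugate addition of pyridine at C3a, iodination of the enolate at C7a, loss of pyridine) needs no base strong enough to remove the C3 hydrogen, and the reversible contact of iodine with the isolated alkenes should have no consequence.

Step 6
Reactants: 11 (4S)-4-[(1E)-2,6-dimethylhepta-1,5-dienyl]-2-iodocyclopent-2-en-1-one
Product: 12 (4S)-4-[(1E)-2,6-dimethylhepta-1,5-dienyl]-2-methylcyclopent-2-en-1-one
Conditions: MeZnCl, PdCl2(dppf) (5 mol %), THF, 0 °C → rt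
Reagents that add atoms: methylzinc chloride C[Zn]Cl
Why: Negishi coupling of the 2-iodoenone with a methylzinc reagent installs the C7a methyl group under essentially neutral conditions, since the organozinc reagent neither adds to the enone on its own nor deprotonates C3.

Step 7
Reactants: 12 (4S)-4-[(1E)-2,6-dimethylhepta-1,5-dienyl]-2-methylcyclopent-2-en-1-one; 13 ethyl vinyl ether; 14 2,2-dimethoxyacetaldehyde
Product: 19 (2S,3S,4S)-4-[(1E)-2,6-dimethylhepta-1,5-dienyl]-3-(1-ethoxyethenyl)-2-[(1R)-1-hydroxy-2,2-dimethoxyethyl]-2-methylcyclopentan-1-one, via 1-ethoxyvinyllithium 15 (not isolated), via cuprate 16 (not isolated), via lithium enolate 17 (not isolated), via chlorozinc enolate 18 (not isolated)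
Conditions: 13, t-BuLi, THF, −78 → 0 °C; CuI (slightly more than 0.5 equiv per Li), THF–Me2S, −78 → −40 °C; 12, −78 → −40 °C; ZnCl2 (Et2O), −78 °C; anhydrous 14, −78 °C; aq NH4Cl–NH3 (pH 8–9) added cold
Reagents that add atoms: none
Why: The cuprate binds the enone π-system, adds at C3a and reductively eliminates to form C3a–C4 and a regiodefined C1–C7a enolate, which after exchange to zinc adds to the aldehyde through a metal-bridged six-membered (Zimmerman–Traxler) transition state to form C7a–C7; no ring is closed. The closest known reaction type is the three-component conjugate addition–aldol coupling of 2-substituted cyclopentenones, and α-alkoxyvinyl cuprates are established acyl-anion equivalents for 1,4-addition. C3a is controlled by C3, because the dienyl chain shields the top face and copper therefore delivers the vinyl group from the bottom (trans-3,4 product). C7a is controlled by C3a, because the new 1-ethoxyvinyl group next to the enolate carbon shields the bottom face, so the aldehyde enters from the top and the methyl group ends cis to C4 and trans to H3a. C7 follows from the chair with the acetal carbon equatorial (O7 anti to C3a), but this centre is erased in step 15, so its selectivity is not needed. The step needs 1,4- over 1,2-addition, no loss of the C3 hydrogen, no enolate equilibration and no retro-aldol cleavage, which are secured by soft copper without free organolithium, by slow proton exchange at −78 °C on an enolate whose carbon C7a bears no hydrogen, by the chelated zinc aldolate and by the cold basic quench.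

Step 8
Reactants: 19 aldol
Product: 20 7-O-tert-butyldimethylsilyl ether of 19
Conditions: TBSOTf, 2,6-lutidine, CH2Cl2, −78 °C
Reagents that add atoms: tert-butyldimethylsilyl triflate CC(C)(C)[Si](C)(C)OS(=O)(=O)C(F)(F)F
Why: A silyl triflate with a hindered pyridine silylates the crowded aldol hydroxyl at low temperature without strong base or free acid, which blocks retro-aldol cleavage and distinguishes O7 from the C1 oxygen, while enol ether and acetal should survive at −78 °C.

Step 9
Reactants: 20 silyl ether
Product: 21 cyclopentanol (20 with C1=O reduced to CHOH; OH drawn on the top face)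
Conditions: NaBH4, MeOH–THF, 0 °C → rt
Reagents that add atoms: none
Why: Borohydride reduction of the only carbonyl group, with hydride expected from the bottom (methyl) face away from the bulky C7 arm, gives the C1 alcohol, whose configuration does not matter because the centre is removed in step 11.

Step 10
Reactants: 21 cyclopentanol
Product: 22 O-(C1) 1H-imidazole-1-carbothioate of 21
Conditions: 1,1′-thiocarbonyldiimidazole, DMAP (cat.), toluene, 90 °C
Reagents that add atoms: 1,1′-thiocarbonyldiimidazole S=C(n1ccnc1)n1ccnc1
Why: Thioacyl transfer under nearly neutral conditions makes the radical precursor and avoids the metal alkoxide of a xanthate synthesis, which could let the silyl group migrate from O7 to O1.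

Step 11
Reactants: 22 imidazole-1-carbothioate
Product: 23 cyclopentane with C1 as CH2 (C3 dienyl top; C3a 1-ethoxyvinyl bottom; C7a methyl bottom and CH(OTBS)CH(OMe)2 top)
Conditions: Bu3SnH, AIBN (cat.), toluene, 100 °C
Reagents that add atoms: none
Why: In this Barton–McCombie deoxygenation the stannyl radical adds to sulfur, the C1–O bond fragments and the secondary C1 radical takes hydrogen from the stannane faster than it can cyclise, since every alkene is placed only for a four-membered or 5-endo ring, so acetal, enol ether, silyl ether and all stereocentres should persist.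

Step 12
Reactants: 23 deoxygenated cyclopentane
Product: 25 7-hydroxy-3-[(1E)-2,6-dimethylhepta-1,5-dienyl]-7a-methyl-1,2,3,3a,7,7a-hexahydro-4H-inden-4-one (trans-fused; H3a and side chain top; 7a-methyl and 7-OH bottom), via keto aldehyde 24 (not isolated)
Conditions: 2 M aq HCl–THF (1:4), rt → 45 °C
Reagents that add atoms: water O
Why: Dilute acid should hydrolyse the enol ether to the C4 methyl ketone, remove the silyl group and open the acetal to the C6 aldehyde, after which the keto aldehyde can condense in only one productive way, C5 onto C6 (intramolecular aldol condensation, 6-enolendo-exo-trig, the C3a enol being able to form only a four-membered ring), on arms that are already trans, and acid is used rather than alkoxide because the C3a hydrogen of trans-hydrindan-4-ones is exchanged readily only by base.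

Step 13
Reactants: 25 hydroxy enone
Product: 26 7-hydroxy-3-[(1E)-2,6-dimethylhepta-1,5-dienyl]-7a-methyloctahydro-4H-inden-4-one (trans-fused)
Conditions: [(Ph3P)CuH]6, H2O, degassed toluene, rt
Reagents that add atoms: none
Why: Stryker's reagent delivers hydride only to the β-carbon C6 of the enone (copper hydride conjugate reduction) and water protonates the copper enolate at C5, so the two isolated trisubstituted alkenes, the hydroxyl group and the C3a centre should stay untouched.

Step 14
Reactants: 26 hydroxy ketone
Product: 27 3-[(1E)-2,6-dimethylhepta-1,5-dienyl]-4,7a-dimethyloctahydro-1H-indene-4,7-diol (4-OH bottom and axial; 4-methyl top; 7-OH bottom and equatorial)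
Conditions: anhydrous CeCl3, MeLi, THF, −78 °C; then 26, −78 °C; H2O
Reagents that add atoms: methyllithium (used as methylcerium dichloride) [Li]C
Why: The weakly basic organocerium reagent adds 1,2 without enolising the epimerisable ketone, and because the axial (bottom) path to C4 is closed by the 1,3-diaxial C7a methyl group it should attack from the top face, placing the new methyl group equatorial and the hydroxyl axial (4R), the sense known for nucleophilic additions to 7a-methyl-trans-hydrindan-4-ones.

Step 15
Reactants: 27 diol
Product: 28 4-hydroxy-7-ketone (27 with C7 as C=O)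
Conditions: Dess–Martin periodinane, CH2Cl2, 0 °C → rt
Reagents that add atoms: none
Why: Dess–Martin oxidation acts only on the secondary alcohol, so both C7 epimers should converge on one ketone, which has no enolisable stereocentre (C7a is quaternary) and whose γ-hydroxyl group cannot undergo retro-aldol cleavage.

Step 16
Reactants: 28 hydroxy ketone
Product: 29 4,7-diol with the 7-OH top and axial (7-epimer of 27)
Conditions: L-Selectride, THF, −78 °C; H2O
Reagents that add atoms: none
Why: The bulky trialkylborohydride avoids the axial path past H3a and the axial H5 and attacks the C7 ketone along the equatorial path, as it does with 2,2-disubstituted cyclohexanones such as 4,4-dimethyl-3-oxo steroids, so the axial (top) alcohol should result.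

Step 17
Reactants: 29 axial alcohol
Product: 30 (3S,3aS,4R,7S,7aS)-7-bromo-3-[(1E)-2,6-dimethylhepta-1,5-dienyl]-4,7a-dimethyloctahydro-1H-inden-4-ol (target)
Conditions: CBr4, PPh3, 2,6-lutidine (acid scavenger), toluene, 0 → 60 °C
Reagents that add atoms: carbon tetrabromide BrC(Br)(Br)Br
Why: In this Appel reaction the secondary alcohol forms the alkoxyphosphonium ion and bromide displaces it from the bottom face with inversion (SN2) to give the equatorial 7S bromide, while the tertiary axial 4-OH, crowded by the C7a methyl group and the side chain, should not be activated and cannot bridge to C7 because the trans ring fusion forbids the boat that this would need.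

Compound list
1 | 6-methylhept-5-en-2-one | CC(=O)CCC=C(C)C | starting material
2 | diethyl 6-methylhepta-1,5-dien-2-yl phosphate | C=C(CCC=C(C)C)OP(=O)(OCC)OCC | intermediate
3 | 6-methylhept-5-en-1-yne | C#CCCC=C(C)C | intermediate
4 | [(1E)-2,6-dimethylhepta-1,5-dienyl]dimethylaluminium | CC(C)=CCC/C(C)=C/[Al](C)C | intermediate
5 | (1E)-1-iodo-2,6-dimethylhepta-1,5-diene | CC(C)=CCC/C(C)=C/I | intermediate
6 | (1R,4S)-cis-4-acetoxycyclopent-2-en-1-ol | CC(=O)O[C@H]1C[C@@H](O)C=C1 | starting material
7 | [(1E)-2,6-dimethylhepta-1,5-dienyl]lithium | CC(C)=CCC/C(C)=C/[Li] | intermediate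
8 | lithium [(1E)-2,6-dimethylhepta-1,5-dienyl](methyl)(pinacolato)borate | [Li+].CC(C)=CCC/C(C)=C/[B-]1(C)OC(C)(C)C(C)(C)O1 | intermediate
9 | (1R,4R)-4-[(1E)-2,6-dimethylhepta-1,5-dienyl]cyclopent-2-en-1-ol | CC(C)=CCC/C(C)=C/[C@@H]1C[C@@H](O)C=C1 | intermediate
10 | (4R)-4-[(1E)-2,6-dimethylhepta-1,5-dienyl]cyclopent-2-en-1-one | CC(C)=CCC/C(C)=C/[C@@H]1CC(=O)C=C1 | intermediate
11 | (4S)-4-[(1E)-2,6-dimethylhepta-1,5-dienyl]-2-iodocyclopent-2-en-1-one | CC(C)=CCC/C(C)=C/[C@@H]1CC(=O)C(I)=C1 | intermediate
12 | (4S)-4-[(1E)-2,6-dimethylhepta-1,5-dienyl]-2-methylcyclopent-2-en-1-one | CC(C)=CCC/C(C)=C/[C@@H]1CC(=O)C(C)=C1 | intermediate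
13 | ethyl vinyl ether | C=COCC | starting material
14 | 2,2-dimethoxyacetaldehyde | COC(OC)C=O | starting material
15 | (1-ethoxyvinyl)lithium | [Li]C(=C)OCC | intermediate
16 | lithium bis(1-ethoxyvinyl)cuprate | [Li+].C=C(OCC)[Cu-]C(=C)OCC | intermediate
17 | lithium C1–C7a enolate after the 1,4-addition | [Li+].CC(C)=CCC/C(C)=C/[C@@H]1CC([O-])=C(C)[C@H]1C(=C)OCC | intermediate
18 | chlorozinc C1–C7a enolate | CC(C)=CCC/C(C)=C/[C@@H]1CC(O[Zn]Cl)=C(C)[C@H]1C(=C)OCC | intermediate
19 | (2S,3S,4S)-4-dienyl-3-(1-ethoxyethenyl)-2-[(1R)-1-hydroxy-2,2-dimethoxyethyl]-2-methylcyclopentan-1-one | CC(C)=CCC/C(C)=C/[C@@H]1CC(=O)[C@](C)([C@@H](O)C(OC)OC)[C@H]1C(=C)OCC | intermediate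
20 | 7-O-TBS ether of 19 | CC(C)=CCC/C(C)=C/[C@@H]1CC(=O)[C@](C)([C@@H](O[Si](C)(C)C(C)(C)C)C(OC)OC)[C@H]1C(=C)OCC | intermediate
21 | C1 alcohol of 20 (OH top) | CC(C)=CCC/C(C)=C/[C@@H]1C[C@H](O)[C@](C)([C@@H](O[Si](C)(C)C(C)(C)C)C(OC)OC)[C@H]1C(=C)OCC | intermediate
22 | O-(C1) imidazole-1-carbothioate of 21 | CC(C)=CCC/C(C)=C/[C@@H]1C[C@H](OC(=S)n2ccnc2)[C@](C)([C@@H](O[Si](C)(C)C(C)(C)C)C(OC)OC)[C@H]1C(=C)OCC | intermediate
23 | C1-deoxygenated cyclopentane | CC(C)=CCC/C(C)=C/[C@@H]1CC[C@](C)([C@@H](O[Si](C)(C)C(C)(C)C)C(OC)OC)[C@H]1C(=C)OCC | intermediate
24 | keto aldehyde (C4 acetyl, C6 formyl, free 7-OH) | CC(C)=CCC/C(C)=C/[C@@H]1CC[C@](C)([C@@H](O)C=O)[C@H]1C(C)=O | intermediate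
25 | trans-fused 7-hydroxy-hydrind-5-en-4-one | CC(C)=CCC/C(C)=C/[C@@H]1CC[C@]2(C)[C@@H](O)C=CC(=O)[C@@H]12 | intermediate
26 | trans-fused 7-hydroxy-hydrindan-4-one | CC(C)=CCC/C(C)=C/[C@@H]1CC[C@]2(C)[C@@H](O)CCC(=O)[C@@H]12 | intermediate
27 | 4,7-diol, 7-OH equatorial | CC(C)=CCC/C(C)=C/[C@@H]1CC[C@]2(C)[C@@H](O)CC[C@@](C)(O)[C@@H]12 | intermediate
28 | 4-hydroxy-7-ketone | CC(C)=CCC/C(C)=C/[C@@H]1CC[C@]2(C)C(=O)CC[C@@](C)(O)[C@@H]12 | intermediate
29 | 4,7-diol, 7-OH axial | CC(C)=CCC/C(C)=C/[C@@H]1CC[C@]2(C)[C@H](O)CC[C@@](C)(O)[C@@H]12 | intermediate
30 | (3S,3aS,4R,7S,7aS)-7-bromo-3-[(1E)-2,6-dimethylhepta-1,5-dienyl]-4,7a-dimethyloctahydro-1H-inden-4-ol | CC(C)=CCC/C(C)=C/[C@@H]1CC[C@]2(C)[C@@H](Br)CC[C@@](C)(O)[C@@H]12 | target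

Total step count: 17. Longest linear sequence: 17 steps (1 → 30). Compounds 6, 13 and 14 are bought and enter at steps 3 and 7.

Steps most likely to fail

**1. Step 7.**
- What may go wrong: slow transfer of the α-alkoxyvinyl ligand to the α-methylated, γ-branched enone; removal of the acidic C3 hydrogen by traces of organolithium; poor reactivity of a copper-laden enolate towards the aldehyde; reversal of the aldol addition on warming or work-up.
- Fallback: the two bond formations are separated. Setting out from 12, cuprate 16 is added in the presence of TMSCl. This accelerates the 1,4-addition and traps the enolate as the trimethylsilyl enol ether F1, which is isolated. MeLi in THF at 0 °C then regenerates the copper-free lithium enolate 17 with unchanged regiochemistry. ZnCl2 followed by 14 at −78 °C brings the route back at 19.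

**2. Step 12.**
- What may go wrong: slow opening of the acetal that sits next to an oxygenated, neopentyl carbon. The resulting long acid exposure could lead to protonation or Prins-type capture of the side-chain alkenes, isomerisation of the free α-hydroxy aldehyde, or epimerisation at C3a.
- Fallback: the two masks react with each other directly instead of being hydrolysed first.
  - Setting out from 23, catalytic TMSOTf with 2,6-di-tert-butyl-4-methylpyridine in dilute CH2Cl2 at −78 °C ionises the acetal. The enol ether carbon C5 attacks C6 (intramolecular Mukaiyama-type acetal aldol reaction) to give the bicyclic mixed ketal F2.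
  - Brief contact with aqueous oxalic acid gives the 6-methoxy ketone F3.
  - Catalytic TsOH in benzene at 40 °C expels methanol to give the 7-silyloxy enone F4.
  - HF·pyridine in THF removes the silyl group and brings the route back at 25.

**3. Step 17.**
- What may go wrong: elimination towards C6; 1,2-shift of the antiperiplanar C7a methyl group if the crowded phosphonium ion ionises before bromide arrives; dehydration of the tertiary alcohol during the heating that the neopentyl displacement needs.
- Fallback: activation and displacement are separated. Setting out from 29, chloromethanesulfonyl chloride in pyridine at 0 °C esterifies only the secondary hydroxyl and gives the 7-chloromethanesulfonate F5, which is isolated. A concentrated soluble bromide source (LiBr or Bu4NBr in toluene at 40–60 °C) then displaces this small, highly reactive but little-ionising leaving group with inversion. This brings the route back at 30.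

Further compounds
F1 | step 7 | trimethylsilyl enol ether of the 1,4-adduct | CC(C)=CCC/C(C)=C/[C@@H]1CC(O[Si](C)(C)C)=C(C)[C@H]1C(=C)OCC
F2 | step 12 | bicyclic 4-ethoxy-4,6-dimethoxy ketal with 7-OTBS (C4 and C6 epimers) | CC(C)=CCC/C(C)=C/[C@@H]1CC[C@]2(C)[C@@H](O[Si](C)(C)C(C)(C)C)C(OC)CC(OC)(OCC)[C@@H]12
F3 | step 12 | 6-methoxy-7-silyloxy-hydrindan-4-one (C6 epimers) | CC(C)=CCC/C(C)=C/[C@@H]1CC[C@]2(C)[C@@H](O[Si](C)(C)C(C)(C)C)C(OC)CC(=O)[C@@H]12
F4 | step 12 | 7-silyloxy-hydrind-5-en-4-one | CC(C)=CCC/C(C)=C/[C@@H]1CC[C@]2(C)[C@@H](O[Si](C)(C)C(C)(C)C)C=CC(=O)[C@@H]12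
F5 | step 17 | 7-chloromethanesulfonate of 29 | CC(C)=CCC/C(C)=C/[C@@H]1CC[C@]2(C)[C@H](OS(=O)(=O)CCl)CC[C@@](C)(O)[C@@H]12
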